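## Structural features

The target 14 is a diarylmethane: two identical benzene rings joined through one sp3 methylene carbon (C7), each ring bonded to C7 at C1. Going round each ring from C1, C2 and C3 carry bromine, C4 and C5 carry free hydroxyls, and C6 is the only ring CH, so each ring is pentasubstituted. The molecule is achiral and has no stereocentre; its twofold symmetry about C7 invites a two-directional synthesis. The fragile elements are the two catechols (oxidised to o-quinones by air in base, by halogens and by many oxidants), the four aryl bromides (lost on hydrogenolysis or halogen–metal exchange) and the doubly benzylic C7 (autoxidation, and acid-promoted ipso cleavage at C1, which is para to the C4 hydroxyl). The real difficulty is regiochemical: the bromines must sit on C2/C3 and C2'/C3' while C6 and C6' stay free, although C6 is activated by the C5 hydroxyl just as C3 is by the C4 hydroxyl, and the rings tolerate few oxidants once the catechol is free. The feature used here is that the run C1–C2(Br)=C3(Br)–C4(O) of each ring is already present in 1, as the γ-carbon, the dibrominated double bond and the lactone carbonyl of its butenolide form. Only C5 and C6 are missing, and they are supplied as the two alkene carbons of 11, whose formyl group is later exchanged for the C5 hydroxyl.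

## Logic of the disconnections

**14 ⇒ 13.** The C5–O and C5'–O bonds are cut and each hydroxyl is traced back to a formyl carbon (the Dakin retron, valid because the C4 hydroxyl is ortho). A formyl group on C5 is exactly the acceptor that a ring-forming cycloaddition needs. Two air-sensitive catechols are replaced by two robust salicylaldehydes. The forward oxidation must convert both formyl groups while sparing the catechols it creates, the C–Br bonds and C7.

**13 ⇒ 10 + 11 (through 12).** In each ring the C4–C5 and C6–C1 bonds are cut, after formally returning water to C1/C6 and re-closing an oxygen bridge between C1 and C4. Removing C5–C6 leaves a furan that holds C1 to C4 (furan C5 = C1, C4 = C2, C3 = C3, C2 = C4) with both bromines already in place. Two benzene rings and four C–C bonds are reduced to one symmetrical bis-furan and two molecules of a C3 enal, with no aromatic bromination anywhere. The forward step must add in one orientation at both furans (C1 to the β-carbon of 11, C4 to its α-carbon) and must aromatise by loss of water across C1/C6.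

**10 ⇒ 8 + 4 (with 3, through 9).** One C7–furan bond (C7–C1') is cut, together with the O–Si bond of the other half. C7 is the natural place: as the exocyclic methylene of 8 it is an electrophile, while C1' of 4 is the nucleophilic furan terminus. The bis-furan is halved into two pieces that both derive from 4. The forward addition must go to the exocyclic CH2 only and not to the brominated β-carbon; the silyl group transferred in the addition should stay on the acceptor-derived furan, so that only one further silylation is needed.

**8 ⇒ 7 ⇒ 4 + 5 (through 6).** The C1=C7 double bond is traced back to a C7–N+ bond next to the acidic γ-position (elimination retron), and then the C1–C7 σ bond is cut (Mannich retron). 5 is a one-carbon electrophile that attaches C7 to C1 and brings its own leaving group. C7 thus comes from a stable commercial salt, and the reactive 8 is released from a storable salt only when needed. The forward steps need aminomethylation at the one unsubstituted furan carbon, prompt quaternisation, and an elimination mild enough to leave the bromides alone.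

**4 ⇒ 2 + 3 and 2 ⇒ 1.** The O–Si bond is cut, and the C1–H bond of 2 is traced back to the C1–OH of the pseudo-acid (reduction retron). All eight carbons C1–C4 and C1'–C4' of 14 and all four bromines then come from one inexpensive C4 building block. The reduction must spare the vinylic bromides and the conjugated alkene, and the enol silylation must not be accompanied by amine attack on the β-bromide.

## Other disconnections considered

**Alternative 1:** The cut is at both C7–C1 bonds; C7 comes at the formate oxidation level from A3 and each ring from the aryl iodide A1. In the forward key step A1 undergoes iodine–magnesium exchange with A2, and two equivalents of the resulting arylmagnesium species add to A3 to give the diarylmethanol A4. Ionic deoxygenation at C7 and cleavage of four methyl ethers would then lead to 14.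
- In its favour: it is convergent and uses one aryl block twice. Exchange of iodine in the presence of two bromines is a dependable chemoselectivity at low temperature. The benzhydrol should be reduced easily, because each C4 methoxy group is para to C1.
- Against it here: A1 is not a commodity. Its contiguous dibromo pattern beside two methoxy groups must be made by stepwise aromatic halogenation, so the C3-versus-C6 problem is only moved into the building block. The arylmagnesium species has an ortho bromine and can collapse to an aryne on warming. The second addition must join two ortho-brominated aryl groups at one carbon, and C7 arrives one oxidation level too high.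
- Comparison, structure: the chosen plan is stronger, since its bromines are never installed on an arene and its phenols are never protected.
- Comparison, mechanism: Alternative 1 is the better, because each step is a standard polar reaction while the twofold cycloaddition is an extrapolation.
- Comparison, step economy: roughly equal — three steps from A1 plus those that A1 itself needs, against seven in all.

**Alternative 2:** The cut is at C2–C3 and C5–C6 of each ring. C6–C1–C2 of both rings and C7 come from one five-carbon chain in the form of the bis-vinamidinium salt A5, and C3–C4–C5 from the ketoester A6. In the forward key step an alkoxide base condenses A5 twice with A6; both α-carbons of each ketone add to the iminium termini, four amine molecules are lost, and both rings close as A7.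
- In its favour: it is a two-directional ring synthesis, equal to the chosen plan in that respect. It places the C4 hydroxyl and the C5 oxygen (as methyl ether) unambiguously. All intermediates are stable salts or esters. The condensation is a dependable arene synthesis, so this key step is at least as secure as the cycloaddition and probably more so, which is a point for the alternative.
- Against it here: A7 carries hydrogen on C2 and an ester on C3, so none of the four bromines is present. C3 would need saponification and bromodecarboxylation. C2 would need an electrophilic bromination that is para to the C5 methoxy group but competes with C6 (ortho to the same group) and with ipso attack at C1 (para to the free C4 hydroxyl), which would cut C1–C7.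
- Comparison, structure: the chosen plan carries the bromines from the start; Alternative 2 postpones the whole regiochemical problem to the end, on an electron-rich and cleavage-prone diarylmethane.
- Comparison, mechanism: the alternative has the safer key step but the less safe endgame.
- Comparison, step economy: the chosen plan is better — at least four steps after the key step against one, plus the preparation of A5.

**Alternative 3:** The cut is at C3–Br and C3'–Br. In the forward key step A8, which has bromine only on C2 and C2', is magnesiated at C3 and C3' with A9 and quenched with A10 to give A11. Cleavage of the four methyl ethers would then give 14.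
- In its favour: C3–H lies between bromine and methoxy and is the most acidic ring position, so the site selectivity is plausible. A8 should be reachable in two steps from a commodity dimethoxyarene (acid-mediated methylene bridging, then bromination para to a methoxy group). The route would have about four steps and only stable intermediates. In step economy and ease of handling this alternative is better than the chosen plan.
- Against it here: the rings are electron-rich, so the magnesium amide may metalate slowly or incompletely, and two metalations are needed in one molecule. Stronger bases would invite aryne formation from the ortho-bromo aryl metal, halogen migration, or deprotonation at the doubly benzylic C7. Four ethers remain to be cleaved.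
- Comparison, structure: the chosen plan places every bromine without any selectivity question; the alternative relies on one clean directed metalation per ring.
- Comparison, mechanism: the two are equal in uncertainty — the alternative depends on the acidity of an electron-rich arene, the chosen plan on the reactivity of a dibrominated diene.
- Comparison, step economy: the alternative is clearly better, about four steps against seven.

Key step: step 6

Remark on the chemistry: every stereocentre that appears on the way (the γ-carbons of 6, 7 and 9 and the sp3 ring carbons of 12) is destroyed later, so these compounds are carried as racemates or diastereomer mixtures; 14 is achiral.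

## Route

Step 1
Reactants: 1 mucobromic acid (3,4-dibromo-5-hydroxyfuran-2(5H)-one, racemic pseudo-acid)
Product: 2 3,4-dibromofuran-2(5H)-one
Conditions: NaBH4, MeOH, 0 °C; then conc. H2SO4, 0 °C to rt
Reagents that add atoms: none
Why: NaBH4 reduces the open-chain aldehyde tautomer of the pseudo-acid to the (Z)-4-hydroxy-2,3-dibromobutenoic acid, which lactonises on acidification (chemoselective carbonyl reduction and lactonisation); at 0 °C the vinylic bromides and the conjugated double bond should not be reduced.

Step 2
Reactants: 2 3,4-dibromofuran-2(5H)-one; 3 tert-butyldimethylsilyl trifluoromethanesulfonate
Product: 4 tert-butyl[(3,4-dibromofuran-2-yl)oxy]dimethylsilane (3,4-dibromo-2-silyloxyfuran)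
Conditions: Et3N, CH2Cl2, 0 °C; pentane, filtration
Reagents that add atoms: none
Why: Soft enolisation (silyl dienol ether formation from a butenolide): O-silylation of the lactone carbonyl acidifies the γ-CH2 and Et3N removes a proton to give the aromatic 2-silyloxyfuran; a tertiary amine at 0 °C should not displace the β-bromide.

Step 3
Reactants: 4 tert-butyl[(3,4-dibromofuran-2-yl)oxy]dimethylsilane; 5 dimethylmethyleneiminium iodide
Product: 7 [(3,4-dibromo-5-oxo-2,5-dihydrofuran-2-yl)methyl]trimethylammonium iodide (racemic), via Mannich base 6 (not isolated)
Conditions: CH2Cl2, 0 °C to rt; aq NaHCO3 wash; then MeI, acetone, rt, filtration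
Reagents that add atoms: iodomethane, CI
Why: Vinylogous Mannich reaction: the preformed iminium ion is attacked by the only unsubstituted furan carbon of 4 while iodide takes the silyl group, so no Lewis acid is needed; the new γ-stereocentre forms as a racemate and is destroyed in step 4. Immediate N-methylation of the crude amine gives the salt 7, which should precipitate and can be stored in place of the labile free base 6.

Step 4
Reactants: 7 [(3,4-dibromo-5-oxo-2,5-dihydrofuran-2-yl)methyl]trimethylammonium iodide
Product: 8 3,4-dibromo-5-methylidenefuran-2(5H)-one
Conditions: aq NaHCO3, CH2Cl2, 0 °C, BHT (cat.); dilute HCl wash; dried solution used directly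
Reagents that add atoms: none
Why: Hofmann-type E1cB elimination of a Mannich-base methiodide: bicarbonate removes the acidic γ-proton and the furanolate expels trimethylamine from C7, under conditions too mild to touch the C–Br bonds. 8 is kept cold and dilute with BHT because γ-methylene butenolides polymerise when concentrated.

Step 5
Reactants: 8 3,4-dibromo-5-methylidenefuran-2(5H)-one; 4 tert-butyl[(3,4-dibromofuran-2-yl)oxy]dimethylsilane; 3 tert-butyldimethylsilyl trifluoromethanesulfonate
Product: 10 bis[3,4-dibromo-5-(tert-butyldimethylsilyloxy)furan-2-yl]methane, via monosilylated Michael adduct 9 (not isolated)
Conditions: TBSOTf (0.1 equiv), CH2Cl2, −78 °C; then Et3N, TBSOTf (1.1 equiv), −78 to 0 °C; pentane, filtration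
Reagents that add atoms: none
Why: Vinylogous Mukaiyama–Michael addition in the 1,6-mode: catalytic TBSOTf O-silylates the carbonyl of 8 to a 2-silyloxyfurfuryl cation, whose exocyclic CH2 (C7) is attacked by the unsubstituted carbon of 4; aromatisation of the acceptor ring to a silyloxyfuran drives the addition and the silyl group of 4 carries the chain. The remaining butenolide of 9 (racemic at its γ-carbon, a centre erased at once) is then converted to the second silyloxyfuran by the soft enolisation of step 2 in the same flask.

Step 6
Reactants: 10 bis[3,4-dibromo-5-(tert-butyldimethylsilyloxy)furan-2-yl]methane; 11 acrolein (prop-2-enal)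
Product: 13 5,5'-methylenebis(3,4-dibromo-2-hydroxybenzaldehyde), via twofold 7-oxanorbornene cycloadduct 12 (not isolated)
Conditions: 11 (6 equiv), BHT (cat.), toluene, 60 °C, sealed tube; evaporate; then TsOH·H2O, THF, rt to 50 °C
Reagents that add atoms: none
Why: Each 2-silyloxyfuran of 10 is an electron-rich diene and 11 is an acceptor alkene, so a normal-demand Diels–Alder reaction should form C6–C1 and C4–C5 at both ends and give 12. The closest known reaction type is the cycloaddition of 2-trialkylsilyloxyfurans with electron-poor alkenes, followed by acid-mediated conversion of the oxanorbornene adducts into phenols. Each benzene ring is closed by the intermolecular [4+2] cycloaddition itself (both ring bonds in one event, a six-membered carbocycle bridged by the former furan oxygen) and is then aromatised: acid cleaves the silyl ketal at C4 to the ketone, which opens the bridge and leaves a tertiary alcohol on C1; in the enol form of the resulting β-keto aldehyde this alcohol ionises to a cyclohexadienyl cation that loses the C6 proton, so that C4 ends as the phenol. No stereocentre survives: the sp3 centres of 12 and all its endo/exo and diastereomeric forms converge on achiral 13. The step needs one orientation of addition, secured by the polarisation of the diene (largest HOMO coefficient on C1, the furan α-carbon without the silyloxy group, which pairs with the β-carbon of 11, while the silyl ketal carbon C4 pairs with the α-carbon), so that the formyl group lands on C5 next to the future phenol. It also needs aromatisation by loss of water and not of bromide, secured because both bromines sit on the C2=C3 double bond, which never becomes sp3, and because C1 alone carries a leaving group next to a C–H (loss towards C7 would give an isotoluene that tautomerises to the same arene). Lewis acids are kept out of the cycloaddition stage so that a stepwise Mukaiyama–Michael pathway with silyl transfer does not compete, and excess 11 is removed before the acid is added.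

Step 7
Reactants: 13 5,5'-methylenebis(3,4-dibromo-2-hydroxybenzaldehyde)
Product: 14 bis(2,3-dibromo-4,5-dihydroxyphenyl)methane
Conditions: 30% aq H2O2 (2.4 equiv), aq NaOH, THF, 0 °C, Ar; then Na2SO3, dilute HCl
Reagents that add atoms: hydrogen peroxide, OO
Why: Dakin oxidation: hydroperoxide anion adds to each formyl group, the aryl group migrates to oxygen with help from the ortho phenoxide, and the aryl formates are saponified in situ to the catechols. The aryl bromides and C7 are inert, and cold, oxygen-free conditions with a reductive acidic quench should limit quinone formation.

## Compound list

1 | mucobromic acid, 3,4-dibromo-5-hydroxyfuran-2(5H)-one (racemic) | OC1OC(=O)C(Br)=C1Br | starting material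
2 | 3,4-dibromofuran-2(5H)-one | O=C1OCC(Br)=C1Br | intermediate
3 | tert-butyldimethylsilyl trifluoromethanesulfonate | CC(C)(C)[Si](C)(C)OS(=O)(=O)C(F)(F)F | starting material
4 | tert-butyl[(3,4-dibromofuran-2-yl)oxy]dimethylsilane | CC(C)(C)[Si](C)(C)Oc1occ(Br)c1Br | intermediate
5 | dimethylmethyleneiminium iodide | C=[N+](C)C.[I-] | starting material
6 | 3,4-dibromo-5-[(dimethylamino)methyl]furan-2(5H)-one (racemic, not isolated) | CN(C)CC1OC(=O)C(Br)=C1Br | intermediate
7 | [(3,4-dibromo-5-oxo-2,5-dihydrofuran-2-yl)methyl]trimethylammonium iodide (racemic) | C[N+](C)(C)CC1OC(=O)C(Br)=C1Br.[I-] | intermediate
8 | 3,4-dibromo-5-methylidenefuran-2(5H)-one | C=C1OC(=O)C(Br)=C1Br | intermediate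
9 | 3,4-dibromo-5-{[3,4-dibromo-5-(tert-butyldimethylsilyloxy)furan-2-yl]methyl}furan-2(5H)-one (racemic, not isolated) | CC(C)(C)[Si](C)(C)Oc1oc(CC2OC(=O)C(Br)=C2Br)c(Br)c1Br | intermediate
10 | bis[3,4-dibromo-5-(tert-butyldimethylsilyloxy)furan-2-yl]methane | CC(C)(C)[Si](C)(C)Oc1oc(Cc2oc(O[Si](C)(C)C(C)(C)C)c(Br)c2Br)c(Br)c1Br | intermediate
11 | acrolein (prop-2-enal) | C=CC=O | starting material
12 | 4,4'-methylenebis{5,6-dibromo-1-[(tert-butyldimethylsilyl)oxy]-7-oxabicyclo[2.2.1]hept-5-ene-2-carbaldehyde} (mixture of diastereomers, not isolated) | O=CC1CC2(CC34CC(C=O)C(O[Si](C)(C)C(C)(C)C)(O3)C(Br)=C4Br)OC1(O[Si](C)(C)C(C)(C)C)C(Br)=C2Br | intermediate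
13 | 5,5'-methylenebis(3,4-dibromo-2-hydroxybenzaldehyde) | O=Cc1cc(Cc2cc(C=O)c(O)c(Br)c2Br)c(Br)c(Br)c1O | intermediate
14 | bis(2,3-dibromo-4,5-dihydroxyphenyl)methane (achiral) | Oc1cc(Cc2cc(O)c(O)c(Br)c2Br)c(Br)c(Br)c1O | target

## Step count and least certain steps

Total step count: 7. Longest linear sequence: 7 steps (1 → 2 → 4 → 7 → 8 → 10 → 13 → 14); 4 enters twice, in steps 3 and 5.

**Step 6 (key step).** The most likely failure is that C–C bond formation stops after the first bond: conjugate addition of the furan C1 to 11 with silyl transfer instead of ring closure. Cycloreversion or hydrolytic desilylation of one furan before both have reacted is also possible. The two bromines lower the diene HOMO and C1 is fully substituted, so the cycloaddition should be slower than with an unsubstituted silyloxyfuran, and the tertiary C1 alcohol is harder to eliminate than a secondary one. The fallback builds the ring before the bridge. It sets out from 4: cycloaddition with 11 under the conditions of step 6 should give the less hindered monomeric cycloadduct 2,3-dibromo-4-[(tert-butyldimethylsilyl)oxy]-7-oxabicyclo[2.2.1]hept-2-ene-5-carbaldehyde F1. TsOH·H2O should open and dehydrate F1 (here at a secondary alcohol) to 3,4-dibromo-2-hydroxybenzaldehyde F2. Two molecules of F2 are then joined with 1,3,5-trioxane in AcOH/conc. H2SO4 at 80–90 °C (acid-mediated hydroxymethylation and Friedel–Crafts alkylation). The only position that is para to the hydroxyl and meta to the formyl group is C5, and the ortho position is blocked by bromine. The fallback comes back to the route at 13.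

**Step 5.** The most likely failure is loss of chemoselectivity at the electrophile: oligomerisation of 8 under the silyl triflate, attack at the brominated β-carbon with displacement of bromide, or a second addition of 9 to another molecule of 8. The fallback sets out from 7 and 2. iPr2NEt in MeCN at 0 °C releases 8 from 7 by elimination in the presence of an excess of the dienolate of 2 (the Mannich-base methiodide variant of the Michael addition), so that 8 never accumulates. This should give 5,5'-methylenebis[3,4-dibromofuran-2(5H)-one] F3 as a meso/racemic mixture. Twofold soft enolisation of F3 with TBSOTf (2.2 equiv) and Et3N in CH2Cl2 at 0 °C comes back to the route at 10.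

**Step 4.** The most likely failure is polymerisation of 8 during handling, together with conjugate addition or vinylic substitution by the liberated trimethylamine. The fallback sets out from 4 and avoids the ammonium salt. Yb(OTf)3-catalysed hydroxymethylation of 4 with aqueous formaldehyde in THF (vinylogous Mukaiyama aldol reaction) should give 3,4-dibromo-5-(hydroxymethyl)furan-2(5H)-one F4. MsCl and Et3N in CH2Cl2 at 0 °C convert F4 into (3,4-dibromo-5-oxo-2,5-dihydrofuran-2-yl)methyl methanesulfonate F5, which eliminates in the same flask. The fallback comes back to the route at 8.

**Step 7.** The most likely failure is over-oxidation: the liberated catechol dianion is oxidised to the o-quinone and beyond by alkaline peroxide before the second formyl group has reacted. The fallback sets out from 13 and keeps the phenols masked during the oxidation.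
- MeI and K2CO3 in DMF give 5,5'-methylenebis(3,4-dibromo-2-methoxybenzaldehyde) F6.
- Baeyer–Villiger oxidation of F6 with mCPBA in CH2Cl2 gives bis(2,3-dibromo-5-formyloxy-4-methoxyphenyl)methane F7.
- K2CO3 in MeOH cleaves the formates of F7 to bis(2,3-dibromo-5-hydroxy-4-methoxyphenyl)methane F8.
- BBr3 in CH2Cl2 (−78 °C to rt) removes the two methyl ethers under non-oxidising conditions, and the fallback comes back to the route at 14.

## Further compounds

F1 | step 6 | 2,3-dibromo-4-[(tert-butyldimethylsilyl)oxy]-7-oxabicyclo[2.2.1]hept-2-ene-5-carbaldehyde (racemic endo/exo mixture) | O=CC1CC2OC1(O[Si](C)(C)C(C)(C)C)C(Br)=C2Br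
F2 | step 6 | 3,4-dibromo-2-hydroxybenzaldehyde | O=Cc1ccc(Br)c(Br)c1O
F3 | step 5 | 5,5'-methylenebis[3,4-dibromofuran-2(5H)-one] (meso/racemic mixture) | O=C1OC(CC2OC(=O)C(Br)=C2Br)C(Br)=C1Br
F4 | step 4 | 3,4-dibromo-5-(hydroxymethyl)furan-2(5H)-one (racemic) | OCC1OC(=O)C(Br)=C1Br
F5 | step 4 | (3,4-dibromo-5-oxo-2,5-dihydrofuran-2-yl)methyl methanesulfonate (racemic) | CS(=O)(=O)OCC1OC(=O)C(Br)=C1Br
F6 | step 7 | 5,5'-methylenebis(3,4-dibromo-2-methoxybenzaldehyde) | COc1c(C=O)cc(Cc2cc(C=O)c(OC)c(Br)c2Br)c(Br)c1Br
F7 | step 7 | bis(2,3-dibromo-5-formyloxy-4-methoxyphenyl)methane | COc1c(OC=O)cc(Cc2cc(OC=O)c(OC)c(Br)c2Br)c(Br)c1Br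
F8 | step 7 | bis(2,3-dibromo-5-hydroxy-4-methoxyphenyl)methane | COc1c(O)cc(Cc2cc(O)c(OC)c(Br)c2Br)c(Br)c1Br
A1 | alternative 1 | 2,3-dibromo-1-iodo-4,5-dimethoxybenzene | COc1cc(I)c(Br)c(Br)c1OC
A2 | alternative 1 | isopropylmagnesium chloride–lithium chloride (iPrMgCl·LiCl) | CC(C)[Mg]Cl.[Li+].[Cl-]
A3 | alternative 1 | ethyl formate | CCOC=O
A4 | alternative 1 | bis(2,3-dibromo-4,5-dimethoxyphenyl)methanol | COc1cc(C(O)c2cc(OC)c(OC)c(Br)c2Br)c(Br)c(Br)c1OC
A5 | alternative 2 | 3,3'-methylenebis(1,1,5,5-tetramethyl-1,5-diazapentadienium) bis(hexafluorophosphate) | CN(C)C=C(CC(C=[N+](C)C)=CN(C)C)C=[N+](C)C.F[P-](F)(F)(F)(F)F.F[P-](F)(F)(F)(F)F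
A6 | alternative 2 | methyl 4-methoxyacetoacetate | COCC(=O)CC(=O)OC
A7 | alternative 2 | dimethyl 5,5'-methylenebis(2-hydroxy-3-methoxybenzoate) | COC(=O)c1cc(Cc2cc(OC)c(O)c(C(=O)OC)c2)cc(OC)c1O
A8 | alternative 3 | bis(2-bromo-4,5-dimethoxyphenyl)methane | COc1cc(Br)c(Cc2cc(OC)c(OC)cc2Br)cc1OC
A9 | alternative 3 | 2,2,6,6-tetramethylpiperidinylmagnesium chloride–lithium chloride (TMPMgCl·LiCl) | CC1(C)CCCC(C)(C)N1[Mg]Cl.[Li+].[Cl-]
A10 | alternative 3 | 1,2-dibromo-1,1,2,2-tetrachloroethane | ClC(Cl)(Br)C(Cl)(Cl)Br
A11 | alternative 3 | bis(2,3-dibromo-4,5-dimethoxyphenyl)methane | COc1cc(Cc2cc(OC)c(OC)c(Br)c2Br)c(Br)c(Br)c1OC
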